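## Structural features

The target is a dihydrochalcone built on a hexasubstituted benzene (ring A). Ring A is fused to a 2,3-dihydrofuran (ring B: O1, C2, C3, C3a, C7a) and carries hydroxyls at C4 and C6, a prenyl group at C5 and a 3-(4-methoxyphenyl)propanoyl chain at C7 that ends in anisyl ring C. The only stereocentre is C2 (S), an O1-bearing methine between the C3 methylene and the non-stereogenic carbinol carbon of the 2-hydroxypropan-2-yl group, so no neighbouring centre can relay stereochemistry to it. Fragile elements are the prenyl alkene held between two phenols (acid closes a chroman), the oxidisable phloroglucinol-type nucleus, the tertiary alcohol β to an aryl ether oxygen (ionisation, dehydration) and the enolisable aryl ketone. The difficulty is twofold: an isolated stereocentre next to a fully substituted carbon, and two different carbon substituents at C5 and C7 of a ring with no free position. The key step uses the fact that C3 is an unsubstituted benzylic CH2 on C3a and C2 is a CH bonded to O1 on C7a. The C2–C3 bond can therefore come from a carbene centred on C3 that inserts into one of the two enantiotopic C–H bonds of the O1–CH2 group of an achiral 2-oxy-2-methylpropyl aryl ether, which closes ring B and creates C2 together. C5 lies between O4 and O6 and C7 between O6 and O1, so both can be addressed afterwards by directed metalation.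

## Logic of the disconnections

21 to 20: the two phenolic O–CH2OMe bonds and the tertiary O–Si bond are cut. All three masks fall to one mild acid, so the gain is a single final operation. The demand is an acid weak enough to leave the prenyl–phenol pair and the tertiary alcohol alone.

20 to 14 and 17: the C7–C(=O) bond is cut, with C7 as an aryl anion flanked by O6 and O1 and the carbonyl carbon as an N-methoxy-N-methylamide. This removes the whole ring C arm in one convergent step. The demand is that metalation at C7 outruns deprotonation at the prenyl CH2 and at C3, and that addition stops at the ketone stage. 17 is traced to 15 by cutting the amide C–N bond.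

14 to 11 and 12: the C5–CH2 bond is cut. C5 sits between two methoxymethyl ethers and should be the most acidic ring position, so the prenyl group is introduced before the acyl group, which would not survive an organolithium. The demand is metalation at C5 in preference to C7 and allylic substitution without transposition.

11 to 9: the O4–CH2OMe bond is exchanged for O4–Si. A methoxymethyl ether is needed at O4 to direct metalation but cannot be present in the key step, where its OCH2 would sit in the same 1,5 relation to the carbene as the wanted O1–CH2. O6 is para to the carbene carbon and out of reach, so it carries its methoxymethyl group from the start and only one group has to be exchanged. The demand is cleavage of the aryl silyl ether without loss of the tertiary triethylsilyl ether.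

9 to 7: the C2–C3 bond is cut (key step). Ring B and the stereocentre vanish and an achiral tosylhydrazone remains. The forward step needs site selectivity, discrimination of two enantiotopic hydrogens and suppression of bimolecular carbene loss. The catalyst chosen is Co(3,5-DitBu-ChenPhyrin), the complex of divalent cobalt with a D2-symmetric porphyrin carrying four chiral 2,2-dimethylcyclopropanecarboxamide units.

7 to 6, 5 and 4: the C=N bond and the two O–Si bonds are cut. A tert-butyldimethylsilyl group on the ortho oxygen offers no C–H in 1,5 reach, and a triethylsilyl group on the tertiary oxygen removes the O–H. The demand is that each silylation finds only its own hydroxyl.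

4 to 2 and 3, and 2 to 1: the ether O–CH2 bond is cut to a phenoxide and an epoxide, which delivers the side chain at its final oxidation level in one step with no alkene hydration next to the aldehyde. 2 is traced to 1 by cutting the O–CH2OMe bond at the para oxygen. The demands are mono-alkylation of one of two equivalent chelated phenols and selective protection of the para hydroxyl.

## Other disconnections considered

Alternative 1: Both ring bonds to C2 (C2–C3 and O1–C2) are cut, so that C2 arrives as a one-carbon ylide unit bearing an ester. In the forward step base expels sulfinate from 3,5-bis(methoxymethoxy)-2-(tosylmethyl)phenol A1 to give an ortho-quinone methide. A chiral sulfonium ylide of tert-butyl acetate adds to its exocyclic methylene, and the phenoxide then displaces the sulfide to give tert-butyl (S)-4,6-bis(methoxymethoxy)-2,3-dihydrobenzofuran-2-carboxylate A2.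
- In favour: two ring bonds form in one metal-free operation. Both methoxymethyl groups can be present from the start because no carbene probes the ortho substituent. On protecting-group economy this is better than the chosen plan.
- Against: the new centre is α to ester and sulfonium in the betaine and α to ester in A2, so it can epimerise before and after ring closure. The methylene terminus is unsubstituted, so no diastereomeric relay supports the induction, and a stoichiometric chiral sulfide is needed. A2 still needs double MeMgBr addition and silylation to reach 11.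
- Comparison: the step count to 11 is about equal (roughly six operations from 1). Structurally the chosen plan delivers the complete side chain in the ring-forming step. Mechanistically it sets a configurationally stable centre under catalyst control.

Alternative 2: Both bonds joining ring B to ring A (C3a–C3 and C7a–O1) are cut. In the forward step the aryl iodide 1-[6-iodo-2,4-bis(methoxymethoxy)-3-(3-methylbut-2-en-1-yl)phenyl]-3-(4-methoxyphenyl)propan-1-one A3 and (S)-triethyl{[2-(oxiran-2-yl)propan-2-yl]oxy}silane A4 react under Pd(OAc)2, a biaryl phosphine and norbornene. Zerovalent palladium inserts into the carbon–iodine bond, the norbornene-derived palladacycle opens the epoxide at its CH2, and the alkoxide couples at the ipso carbon to give the fully protected target A5, identical with 20.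
- In favour: it is the most convergent plan, better than the chosen one on that count. The stereocentre comes from an enantiopure epoxide whose C–O bond is never broken, so stereochemical certainty is also better.
- Against: A3 is a pentasubstituted iodoarene with iodine next to the ketone. Making it would need the same two regiocontrolled metalations plus an iodination. The C–H to be palladated is flanked by a methoxymethyl ether, the prenyl alkene can insert into aryl–palladium species, and A4 needs a resolution.
- Comparison: the longest linear sequence could be shorter, but the total count is about the same or higher. Mechanistically a multi-event palladium relay meets more competing sites than an intramolecular carbene radical.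

Alternative 3: The O1–C2 bond is traced back to an O1–CMe2 bond in a six-membered ring. In the forward step buffered aqueous solvolysis of (3R)-5,7-bis(methoxymethoxy)-2,2-dimethylchroman-3-yl methanesulfonate A6 lets the aryl oxygen displace the mesylate with inversion. Water then opens the bridged oxonium ion at the tertiary carbon to give (S)-2-[4,6-bis(methoxymethoxy)-2,3-dihydrobenzofuran-2-yl]propan-2-ol A7.
- In favour: the configuration would derive from a dependable asymmetric epoxidation of a 2,2-dimethylchromene with a Mn(salen)Cl catalyst, followed by stereospecific steps. That is more predictable than induction on an untested C–H substrate and is better on this point. Both methoxymethyl groups are in place and A7 is one silylation from 11, which is equal or better on protecting groups.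
- Against: the oxonium ion has several exits (return to the chromanol, elimination, loss of a proton from the tertiary cation). The very electron-rich ring can participate through its ipso carbon, and the acetals must survive the acid set free. Chromene construction, epoxidation, reductive opening and mesylation make the path to 11 about as long as the chosen one or longer.
- Comparison: this plan only reorganises C–O bonds on a finished carbon skeleton, whereas the chosen plan forms the C–C bond, the ring and the stereocentre in one catalytic step from an achiral precursor.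

Key step: step 6

Assumption: the sense of induction of Co(3,5-DitBu-ChenPhyrin) on this ether cannot be predicted with certainty; the catalyst antipode that delivers S at C2 is used, both being accessible from the enantiomers of 2,2-dimethylcyclopropanecarboxamide.

## Route

Step 1
Reactants: 1 2,4,6-trihydroxybenzaldehyde
Product: 2 2,6-dihydroxy-4-(methoxymethoxy)benzaldehyde
Conditions: MOMCl (1.05 equiv), i-Pr2NEt (1.1 equiv), CH2Cl2/THF, −10 → 0 °C
Reagents that add atoms: chloromethyl methyl ether, COCCl
Why: Williamson-type O-alkylation; the para hydroxyl is the most acidic and is not held in a hydrogen bond to the formyl oxygen, so one equivalent of reagent should protect it selectively.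

Step 2
Reactants: 2 2,6-dihydroxy-4-(methoxymethoxy)benzaldehyde; 3 2,2-dimethyloxirane
Product: 4 2-hydroxy-6-(2-hydroxy-2-methylpropoxy)-4-(methoxymethoxy)benzaldehyde
Conditions: K2CO3 (1.0 equiv), 3 (1.3 equiv), DMF, 85 °C, sealed vessel
Reagents that add atoms: none
Why: Base-mediated SN2 opening of the epoxide by a phenoxide at the unsubstituted carbon gives the tertiary alcohol directly. Mono-alkylation is expected because the phenoxide of 2 keeps one chelate to the formyl oxygen whereas deprotonation of 4 would break its only one.

Step 3
Reactants: 4 2-hydroxy-6-(2-hydroxy-2-methylpropoxy)-4-(methoxymethoxy)benzaldehyde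
Product: 5 2-[(tert-butyldimethylsilyl)oxy]-6-(2-hydroxy-2-methylpropoxy)-4-(methoxymethoxy)benzaldehyde
Conditions: TBSCl (1.2 equiv), imidazole (2.5 equiv), DMAP (cat.), DMF, 0 °C → rt
Reagents that add atoms: tert-butyldimethylsilyl chloride, CC(C)(C)[Si](C)(C)Cl
Why: Silylation of the phenol; the tertiary alcohol does not react with the silyl chloride under these conditions. The group is chosen because silicon carries no hydrogen that the later carbene could reach in a 1,5 relation.

Step 4
Reactants: 5 2-[(tert-butyldimethylsilyl)oxy]-6-(2-hydroxy-2-methylpropoxy)-4-(methoxymethoxy)benzaldehyde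
Product: 6 2-[(tert-butyldimethylsilyl)oxy]-4-(methoxymethoxy)-6-[2-methyl-2-(triethylsilyloxy)propoxy]benzaldehyde
Conditions: TESOTf (1.2 equiv), 2,6-lutidine (2 equiv), CH2Cl2, −78 °C, 30 min
Reagents that add atoms: triethylsilyl trifluoromethanesulfonate, CC[Si](CC)(CC)OS(=O)(=O)C(F)(F)F
Why: Silyl triflate silylation of a tertiary alcohol is fast at low temperature, where the aryl acetal and the deactivated aldehyde should not be touched. The cap removes the O–H that could protonate the diazo compound or trap the carbene.

Step 5
Reactants: 6 2-[(tert-butyldimethylsilyl)oxy]-4-(methoxymethoxy)-6-[2-methyl-2-(triethylsilyloxy)propoxy]benzaldehyde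
Product: 7 (E)-N′-{2-[(tert-butyldimethylsilyl)oxy]-4-(methoxymethoxy)-6-[2-methyl-2-(triethylsilyloxy)propoxy]benzylidene}-4-methylbenzenesulfonohydrazide
Conditions: TsNHNH2 (1.05 equiv), THF, 4 Å sieves, rt → 40 °C
Reagents that add atoms: 4-methylbenzenesulfonohydrazide, Cc1ccc(cc1)S(=O)(=O)NN
Why: Hydrazone condensation of an aldehyde; no acid catalyst is added, so the silyl ethers and the acetal should survive.

Step 6
Reactants: 7 (E)-N′-{2-[(tert-butyldimethylsilyl)oxy]-4-(methoxymethoxy)-6-[2-methyl-2-(triethylsilyloxy)propoxy]benzylidene}-4-methylbenzenesulfonohydrazide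
Product: 9 (2S)-4-[(tert-butyldimethylsilyl)oxy]-6-(methoxymethoxy)-2-[2-(triethylsilyloxy)propan-2-yl]-2,3-dihydro-1-benzofuran, via aryldiazomethane 8 (not isolated)
Conditions: Cs2CO3 (2.0 equiv), Co(3,5-DitBu-ChenPhyrin) (3 mol %), toluene (degassed), 40 °C, N2
Reagents that add atoms: none
Why: Cs2CO3 removes the N–H proton of 7 and the salt loses p-toluenesulfinate (Bamford–Stevens) to give 8, which the divalent cobalt metalloradical decomposes with loss of N2 to an α-cobalt benzyl radical on trivalent cobalt. This carbene radical abstracts one hydrogen of the ether O–CH2 through a six-membered 1,5 transition state, and the α-alkoxy radical at the future C2 then attacks C3 with homolytic displacement of divalent cobalt, forming C2–C3 and returning the catalyst. The closest known reaction type is the enantioselective 1,5 C–H alkylation of aryldiazomethanes generated in situ from tosylhydrazones under cobalt amidoporphyrin catalysis; a neopentyl-type O–CH2 extends its scope and is not a new reaction. Ring B closes by a 5-exo-tet radical substitution, C2 onto C3 with the C–Co bond breaking outside the ring. C2 is the only new stereocentre and is set by the catalyst alone: the amide-lined D2-symmetric cavity distinguishes the two enantiotopic hydrogens in the abstraction and holds the short-lived radical so that closure occurs on one face before it rotates. The step needs site selectivity, enantioselectivity and suppression of azine or stilbene formation. The substrate secures these because the O–CH2 is the only C–H in 1,5 reach (O4 bears a silyl group, the methoxymethyl group is para, the tertiary oxygen is capped), the carbene carbon has no β-hydrogen for a 1,2-shift, and its two ortho substituents shield it from a second molecule of 8.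

Step 7
Reactants: 9 (2S)-4-[(tert-butyldimethylsilyl)oxy]-6-(methoxymethoxy)-2-[2-(triethylsilyloxy)propan-2-yl]-2,3-dihydro-1-benzofuran
Product: 11 (2S)-4,6-bis(methoxymethoxy)-2-[2-(triethylsilyloxy)propan-2-yl]-2,3-dihydro-1-benzofuran, via tetrabutylammonium phenoxide 10 (not isolated)
Conditions: TBAF (1.05 equiv), THF, −78 °C, 10 min; then MOMCl (2.5 equiv), i-Pr2NEt (scavenger), −78 → 0 °C
Reagents that add atoms: chloromethyl methyl ether, COCCl
Why: Fluoride cleaves an aryl silyl ether far faster than a hindered tertiary alkyl silyl ether, and one equivalent leaves no fluoride for the latter. The ammonium phenoxide is alkylated in the same flask (Williamson-type), so the air-sensitive phenol is never handled.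

Step 8
Reactants: 11 (2S)-4,6-bis(methoxymethoxy)-2-[2-(triethylsilyloxy)propan-2-yl]-2,3-dihydro-1-benzofuran; 12 prenyl bromide (1-bromo-3-methylbut-2-ene)
Product: 14 (2S)-4,6-bis(methoxymethoxy)-5-(3-methylbut-2-en-1-yl)-2-[2-(triethylsilyloxy)propan-2-yl]-2,3-dihydro-1-benzofuran, via 5-lithio arene 13 (not isolated)
Conditions: n-BuLi (1.15 equiv), THF, 0 °C, 1 h; CuBr·SMe2 (0.2 equiv), −40 °C; 12 (1.5 equiv), −40 → 0 °C
Reagents that add atoms: none
Why: Directed ortho-metalation; C5–H lies between two chelating methoxymethyl ethers and should be removed first, and copper-assisted allylic substitution of the primary bromide gives the linear prenyl arene. C2 has no acidic hydrogen and is not affected.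

Step 9
Reactants: 15 3-(4-methoxyphenyl)propanoic acid
Product: 17 N-methoxy-3-(4-methoxyphenyl)-N-methylpropanamide, via acyl imidazole 16 (not isolated)
Conditions: 1,1′-carbonyldiimidazole (1.1 equiv), CH2Cl2, rt, 1 h; then MeNH(OMe)·HCl (1.2 equiv), rt
Reagents that add atoms: N,O-dimethylhydroxylamine hydrochloride, CNOC.Cl
Why: Amide coupling through the acyl imidazole, a standard preparation of an N-methoxy-N-methylamide.

Step 10
Reactants: 14 (2S)-4,6-bis(methoxymethoxy)-5-(3-methylbut-2-en-1-yl)-2-[2-(triethylsilyloxy)propan-2-yl]-2,3-dihydro-1-benzofuran; 17 N-methoxy-3-(4-methoxyphenyl)-N-methylpropanamide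
Product: 20 1-[(2S)-4,6-bis(methoxymethoxy)-5-(3-methylbut-2-en-1-yl)-2-[2-(triethylsilyloxy)propan-2-yl]-2,3-dihydro-1-benzofuran-7-yl]-3-(4-methoxyphenyl)propan-1-one, via 7-lithio arene 18 (not isolated), via lithium hemiaminal alkoxide 19 (not isolated)
Conditions: n-BuLi (1.2 equiv), THF, −20 → 0 °C, 1 h; 17 (1.4 equiv), −78 → 0 °C; then H2O
Reagents that add atoms: none
Why: Directed ortho-metalation at the only ring hydrogen, flanked by the C6 methoxymethyl ether and the tied-back ring oxygen O1, followed by Weinreb ketone synthesis. The chelated adduct 19 holds the carbonyl masked until work-up, so a single addition is expected.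

Step 11
Reactants: 20 1-[(2S)-4,6-bis(methoxymethoxy)-5-(3-methylbut-2-en-1-yl)-2-[2-(triethylsilyloxy)propan-2-yl]-2,3-dihydro-1-benzofuran-7-yl]-3-(4-methoxyphenyl)propan-1-one
Product: 21 1-[(2S)-4,6-dihydroxy-2-(2-hydroxypropan-2-yl)-5-(3-methylbut-2-en-1-yl)-2,3-dihydro-1-benzofuran-7-yl]-3-(4-methoxyphenyl)propan-1-one
Conditions: HCl (1.25 mol/L in MeOH), MeOH/THF, 0 °C → rt
Reagents that add atoms: none
Why: Acid-catalysed acetal methanolysis and desilylation; dilute anhydrous acid at or below room temperature should remove all three groups before phenol addition to the prenyl alkene or ionisation of the tertiary alcohol sets in. C2 is an unactivated ether carbon and keeps its configuration.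

## Compound list

1 | 2,4,6-trihydroxybenzaldehyde | O=Cc1c(O)cc(O)cc1O | starting material
2 | 2,6-dihydroxy-4-(methoxymethoxy)benzaldehyde | COCOc1cc(O)c(C=O)c(O)c1 | intermediate
3 | 2,2-dimethyloxirane | CC1(C)CO1 | starting material
4 | 2-hydroxy-6-(2-hydroxy-2-methylpropoxy)-4-(methoxymethoxy)benzaldehyde | COCOc1cc(O)c(C=O)c(OCC(C)(C)O)c1 | intermediate
5 | 2-[(tert-butyldimethylsilyl)oxy]-6-(2-hydroxy-2-methylpropoxy)-4-(methoxymethoxy)benzaldehyde | COCOc1cc(O[Si](C)(C)C(C)(C)C)c(C=O)c(OCC(C)(C)O)c1 | intermediate
6 | 2-[(tert-butyldimethylsilyl)oxy]-4-(methoxymethoxy)-6-[2-methyl-2-(triethylsilyloxy)propoxy]benzaldehyde | COCOc1cc(O[Si](C)(C)C(C)(C)C)c(C=O)c(OCC(C)(C)O[Si](CC)(CC)CC)c1 | intermediate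
7 | (E)-tosylhydrazone of 6 | COCOc1cc(O[Si](C)(C)C(C)(C)C)c(/C=N/NS(=O)(=O)c2ccc(C)cc2)c(OCC(C)(C)O[Si](CC)(CC)CC)c1 | intermediate
8 | {2-[(tert-butyldimethylsilyl)oxy]-4-(methoxymethoxy)-6-[2-methyl-2-(triethylsilyloxy)propoxy]phenyl}diazomethane | COCOc1cc(O[Si](C)(C)C(C)(C)C)c(C=[N+]=[N-])c(OCC(C)(C)O[Si](CC)(CC)CC)c1 | intermediate
9 | (2S)-4-[(tert-butyldimethylsilyl)oxy]-6-(methoxymethoxy)-2-[2-(triethylsilyloxy)propan-2-yl]-2,3-dihydro-1-benzofuran | COCOc1cc(O[Si](C)(C)C(C)(C)C)c2c(c1)O[C@H](C(C)(C)O[Si](CC)(CC)CC)C2 | intermediate
10 | (2S)-6-(methoxymethoxy)-2-[2-(triethylsilyloxy)propan-2-yl]-2,3-dihydro-1-benzofuran-4-ol, formed as its tetrabutylammonium phenoxide | COCOc1cc(O)c2c(c1)O[C@H](C(C)(C)O[Si](CC)(CC)CC)C2 | intermediate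
11 | (2S)-4,6-bis(methoxymethoxy)-2-[2-(triethylsilyloxy)propan-2-yl]-2,3-dihydro-1-benzofuran | COCOc1cc(OCOC)c2c(c1)O[C@H](C(C)(C)O[Si](CC)(CC)CC)C2 | intermediate
12 | prenyl bromide | CC(C)=CCBr | starting material
13 | 5-lithio derivative of 11 | COCOc1c([Li])c(OCOC)c2c(c1)O[C@H](C(C)(C)O[Si](CC)(CC)CC)C2 | intermediate
14 | (2S)-4,6-bis(methoxymethoxy)-5-(3-methylbut-2-en-1-yl)-2-[2-(triethylsilyloxy)propan-2-yl]-2,3-dihydro-1-benzofuran | COCOc1c(CC=C(C)C)c(OCOC)c2c(c1)O[C@H](C(C)(C)O[Si](CC)(CC)CC)C2 | intermediate
15 | 3-(4-methoxyphenyl)propanoic acid | COc1ccc(CCC(=O)O)cc1 | starting material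
16 | 1-(1H-imidazol-1-yl)-3-(4-methoxyphenyl)propan-1-one | COc1ccc(CCC(=O)n2ccnc2)cc1 | intermediate
17 | N-methoxy-3-(4-methoxyphenyl)-N-methylpropanamide | COc1ccc(CCC(=O)N(C)OC)cc1 | intermediate
18 | 7-lithio derivative of 14 | COCOc1c(CC=C(C)C)c(OCOC)c2c(c1[Li])O[C@H](C(C)(C)O[Si](CC)(CC)CC)C2 | intermediate
19 | lithium alkoxide of the N-methoxy-N-methyl hemiaminal from 18 and 17 (both epimers at the carbinol carbon) | COc1ccc(CCC(O[Li])(N(C)OC)c2c(OCOC)c(CC=C(C)C)c(OCOC)c3c2O[C@H](C(C)(C)O[Si](CC)(CC)CC)C3)cc1 | intermediate
20 | 1-[(2S)-4,6-bis(methoxymethoxy)-5-(3-methylbut-2-en-1-yl)-2-[2-(triethylsilyloxy)propan-2-yl]-2,3-dihydro-1-benzofuran-7-yl]-3-(4-methoxyphenyl)propan-1-one | COc1ccc(CCC(=O)c2c(OCOC)c(CC=C(C)C)c(OCOC)c3c2O[C@H](C(C)(C)O[Si](CC)(CC)CC)C3)cc1 | intermediate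
21 | 1-[(2S)-4,6-dihydroxy-2-(2-hydroxypropan-2-yl)-5-(3-methylbut-2-en-1-yl)-2,3-dihydro-1-benzofuran-7-yl]-3-(4-methoxyphenyl)propan-1-one | COc1ccc(CCC(=O)c2c(O)c(CC=C(C)C)c(O)c3c2O[C@H](C(C)(C)O)C3)cc1 | target

## Step count and least certain steps

Total: 11 steps. Longest linear sequence: 10 steps (steps 1 to 8, 10 and 11); step 9 is a one-step side branch.

Step 6 (key step). The hydrogen abstraction at the neopentyl-type methylene may be slow next to the fully substituted carbon. Azine formation could then take over, or protonation of the very electron-rich diazo carbon followed by sulfinate capture. Enantiotopic discrimination may also be incomplete, or the carbonate base may strip the aryl silyl group. The fallback replaces C–H insertion by asymmetric hydrogenation of a benzofuran; it sets out from 1 and returns at 11.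
- 1 with two equivalents of MOMCl should give 2-hydroxy-4,6-bis(methoxymethoxy)benzaldehyde F1.
- Rap–Stoermer condensation with chloroacetone and K2CO3 should give 1-[4,6-bis(methoxymethoxy)-1-benzofuran-2-yl]ethan-1-one F2.
- MeMgBr should give 2-[4,6-bis(methoxymethoxy)-1-benzofuran-2-yl]propan-2-ol F3.
- TESOTf and 2,6-lutidine at −78 °C should give 4,6-bis(methoxymethoxy)-2-[2-(triethylsilyloxy)propan-2-yl]-1-benzofuran F4.
- Hydrogenation of the furan double bond with Ru(cod)(2-methylallyl)2, the chiral carbene precursor SINpEt·HBF4 and KOt-Bu under H2, with the ligand antipode chosen for S, should give 11.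

Step 2. A second alkylation of the remaining phenol may occur, or the chelated phenoxide may open the epoxide so slowly that the aldehyde degrades under hot base. The fallback sets out from 2 and returns at 4. Mitsunobu etherification with 2-methylprop-2-en-1-ol (PPh3, DIAD) should give 2-hydroxy-4-(methoxymethoxy)-6-[(2-methylprop-2-en-1-yl)oxy]benzaldehyde F5. Mukaiyama hydration of the 1,1-disubstituted alkene (Co(acac)2, PhSiH3, O2) should then give 4.

Step 8. Metalation may occur at C7, where the tied-back ring oxygen also directs, in competition with C5. The allylic bromide may also react with transposition or by halogen–metal exchange. If C7 metalation is favoured, the order of events is inverted, setting out from 11 and returning at 21.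
- Metalation of 11 and acylation with 17 should give 1-[(2S)-4,6-bis(methoxymethoxy)-2-[2-(triethylsilyloxy)propan-2-yl]-2,3-dihydro-1-benzofuran-7-yl]-3-(4-methoxyphenyl)propan-1-one F6.
- Methanolic HCl should give 1-[(2S)-4,6-dihydroxy-2-(2-hydroxypropan-2-yl)-2,3-dihydro-1-benzofuran-7-yl]-3-(4-methoxyphenyl)propan-1-one F7.
- C-Prenylation of its phenoxide with 12 and aqueous KOH at 0 °C should give 21. This is the classical nuclear alkylation of an acylphloroglucinol, and C5 is the only free ring position.

Step 10. The base may deprotonate the benzylic and allylic CH2 of the prenyl group, or C3, where β-elimination of O1 would open ring B. The hindered aryllithium may also enolise the amide. The fallback sets out from 14 and returns at 18. Iodination with N-iodosuccinimide in MeCN at 0 °C should give (2S)-7-iodo-4,6-bis(methoxymethoxy)-5-(3-methylbut-2-en-1-yl)-2-[2-(triethylsilyloxy)propan-2-yl]-2,3-dihydro-1-benzofuran F8. Iodine–lithium exchange with t-BuLi (2 equiv) at −78 °C then gives 18 within minutes and without a long-lived strong base, and 18 is acylated with 17 as before.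

Step 11. Acid may promote addition of a phenol to the prenyl alkene (chroman formation) or ionisation of the tertiary alcohol before the more hindered acetal at O4 is gone. The fallback avoids Brønsted acid; it sets out from 20 and returns at 21. TBAF buffered with AcOH should give 1-[(2S)-2-(2-hydroxypropan-2-yl)-4,6-bis(methoxymethoxy)-5-(3-methylbut-2-en-1-yl)-2,3-dihydro-1-benzofuran-7-yl]-3-(4-methoxyphenyl)propan-1-one F9. Lewis acid–thiol transacetalisation (ZnBr2, n-PrSH, CH2Cl2, 0 °C, minutes) should then remove both methoxymethyl groups to give 21.

## Further compounds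

F1 | step 6 | 2-hydroxy-4,6-bis(methoxymethoxy)benzaldehyde | COCOc1cc(O)c(C=O)c(OCOC)c1
F2 | step 6 | 1-[4,6-bis(methoxymethoxy)-1-benzofuran-2-yl]ethan-1-one | COCOc1cc(OCOC)c2cc(C(C)=O)oc2c1
F3 | step 6 | 2-[4,6-bis(methoxymethoxy)-1-benzofuran-2-yl]propan-2-ol | COCOc1cc(OCOC)c2cc(C(C)(C)O)oc2c1
F4 | step 6 | 4,6-bis(methoxymethoxy)-2-[2-(triethylsilyloxy)propan-2-yl]-1-benzofuran | COCOc1cc(OCOC)c2cc(C(C)(C)O[Si](CC)(CC)CC)oc2c1
F5 | step 2 | 2-hydroxy-4-(methoxymethoxy)-6-[(2-methylprop-2-en-1-yl)oxy]benzaldehyde | C=C(C)COc1cc(OCOC)cc(O)c1C=O
F6 | step 8 | 1-[(2S)-4,6-bis(methoxymethoxy)-2-[2-(triethylsilyloxy)propan-2-yl]-2,3-dihydro-1-benzofuran-7-yl]-3-(4-methoxyphenyl)propan-1-one | COc1ccc(CCC(=O)c2c(OCOC)cc(OCOC)c3c2O[C@H](C(C)(C)O[Si](CC)(CC)CC)C3)cc1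
F7 | step 8 | 1-[(2S)-4,6-dihydroxy-2-(2-hydroxypropan-2-yl)-2,3-dihydro-1-benzofuran-7-yl]-3-(4-methoxyphenyl)propan-1-one | COc1ccc(CCC(=O)c2c(O)cc(O)c3c2O[C@H](C(C)(C)O)C3)cc1
F8 | step 10 | (2S)-7-iodo-4,6-bis(methoxymethoxy)-5-(3-methylbut-2-en-1-yl)-2-[2-(triethylsilyloxy)propan-2-yl]-2,3-dihydro-1-benzofuran | COCOc1c(CC=C(C)C)c(OCOC)c2c(c1I)O[C@H](C(C)(C)O[Si](CC)(CC)CC)C2
F9 | step 11 | 1-[(2S)-2-(2-hydroxypropan-2-yl)-4,6-bis(methoxymethoxy)-5-(3-methylbut-2-en-1-yl)-2,3-dihydro-1-benzofuran-7-yl]-3-(4-methoxyphenyl)propan-1-one | COc1ccc(CCC(=O)c2c(OCOC)c(CC=C(C)C)c(OCOC)c3c2O[C@H](C(C)(C)O)C3)cc1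
A1 | alternative 1 | 3,5-bis(methoxymethoxy)-2-(tosylmethyl)phenol | COCOc1cc(O)c(CS(=O)(=O)c2ccc(C)cc2)c(OCOC)c1
A2 | alternative 1 | tert-butyl (S)-4,6-bis(methoxymethoxy)-2,3-dihydrobenzofuran-2-carboxylate | COCOc1cc(OCOC)c2c(c1)O[C@H](C(=O)OC(C)(C)C)C2
A3 | alternative 2 | 1-[6-iodo-2,4-bis(methoxymethoxy)-3-(3-methylbut-2-en-1-yl)phenyl]-3-(4-methoxyphenyl)propan-1-one | COc1ccc(CCC(=O)c2c(I)cc(OCOC)c(CC=C(C)C)c2OCOC)cc1
A4 | alternative 2 | (S)-triethyl{[2-(oxiran-2-yl)propan-2-yl]oxy}silane | CC[Si](CC)(CC)OC(C)(C)[C@@H]1CO1
A5 | alternative 2 | fully protected target (bis-methoxymethyl ether, triethylsilyl ether), identical with 20 | COc1ccc(CCC(=O)c2c(OCOC)c(CC=C(C)C)c(OCOC)c3c2O[C@H](C(C)(C)O[Si](CC)(CC)CC)C3)cc1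
A6 | alternative 3 | (3R)-5,7-bis(methoxymethoxy)-2,2-dimethylchroman-3-yl methanesulfonate | COCOc1cc(OCOC)c2c(c1)OC(C)(C)[C@H](OS(C)(=O)=O)C2
A7 | alternative 3 | (S)-2-[4,6-bis(methoxymethoxy)-2,3-dihydrobenzofuran-2-yl]propan-2-ol | COCOc1cc(OCOC)c2c(c1)O[C@H](C(C)(C)O)C2
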